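**Plan**
Cuts: the 3-OH and 5-OH go back to a benzyl and a methyl ether, and the 8-OMe to a phenol. Ring A is then cut at C5–C6, C7–C8 and C8–C8a, and ring C at C2–C3, O1–C8a and C4a–C8a.
Enabling feature: ring A has oxygen on C5 and C8 para to each other, OMe on C7 and H on C6, and it shares the C4a=C8a double bond with ring C. This pattern maps onto a methoxycarbene carbon (C5), HC≡COMe (C6, C7), one CO (C8) and the alkene of a 4-pyranone whose CH next to O1 is free.
Forward: ring B is bought. Ring C is closed from ethyl 4-(benzyloxy)acetoacetate (C3, C4, C4a and, as its ester carbon, C5), DMF dimethyl acetal (C8a) and 3,4,5-trimethoxybenzoyl chloride (C2).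
The ester carbon is raised to a methoxycarbene on zerovalent chromium through the acid chloride and Na2Cr(CO)5. Benzannulation with methoxyacetylene closes ring A last, and O8-methylation and BCl3 finish the route.
Stereochemistry: the target has no stereocentre and no stereogenic double bond, so none has to be set.

Key step: step 7

Remark: the aminomethylidene double bonds of the push–pull enaminones rotate easily and vanish on cyclisation, so they are drawn without geometry; the η6 bond of the arene–Cr(CO)3 complex cannot be written in SMILES and is shown as two dot-joined parts.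

Step 1
Reactants: 1 ethyl 4-(benzyloxy)-3-oxobutanoate; 2 N,N-dimethylformamide dimethyl acetal
Product: 3 ethyl 4-(benzyloxy)-2-[(dimethylamino)methylidene]-3-oxobutanoate
Conditions: 2 (1.1 equiv), toluene, 0 °C → rt
Reagents that add atoms: none
Why: Condensation of an active methylene with an amide acetal (enaminone formation): the C2 methylene between the two carbonyls is by far the most acidic site, so one equivalent of 2 reacts there and leaves the benzyloxy-bearing C4 methylene free for the next step.

Step 2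
Reactants: 3 ethyl 4-(benzyloxy)-2-[(dimethylamino)methylidene]-3-oxobutanoate; 4 3,4,5-trimethoxybenzoyl chloride
Product: 6 ethyl 5-(benzyloxy)-4-oxo-6-(3,4,5-trimethoxyphenyl)-4H-pyran-3-carboxylate, via acylated enaminone 5 (not isolated)
Conditions: LiN(SiMe3)2 (2.5 equiv), THF, −78 °C, 3 and 4 added together; then 2 M aq. HCl, 0 °C → rt
Reagents that add atoms: none
Why: Claisen-type C-acylation of the γ-deprotonated enaminone by the aroyl chloride present in situ gives 5, whose enol oxygen on acidification adds to the aminomethylidene carbon and expels dimethylamine (addition–elimination), which is the established construction of 6-substituted 4-pyranone-3-carboxylates and also tolerates a γ-alkoxy group.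

Step 3
Reactants: 6 ethyl 5-(benzyloxy)-4-oxo-6-(3,4,5-trimethoxyphenyl)-4H-pyran-3-carboxylate
Product: 8 5-(benzyloxy)-4-oxo-6-(3,4,5-trimethoxyphenyl)-4H-pyran-3-carboxylic acid, via trimethylstannyl ester 7 (not isolated)
Conditions: Me3SnOH (4 equiv), ClCH2CH2Cl, 80 °C; then 1 M aq. HCl wash
Reagents that add atoms: trimethyltin hydroxide, C[Sn](C)(C)O
Why: Trimethyltin hydroxide ester hydrolysis delivers hydroxide to the tin-activated ester carbonyl under essentially neutral conditions, which spares the pyranone CH next to the ring oxygen that free hydroxide would attack with ring opening, and it leaves the benzyl and methyl ethers alone.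

Step 4
Reactants: 8 5-(benzyloxy)-4-oxo-6-(3,4,5-trimethoxyphenyl)-4H-pyran-3-carboxylic acid
Product: 9 5-(benzyloxy)-4-oxo-6-(3,4,5-trimethoxyphenyl)-4H-pyran-3-carbonyl chloride
Conditions: (COCl)2 (1.5 equiv), DMF (cat.), CH2Cl2, 0 °C → rt; evaporate, use crude
Reagents that add atoms: oxalyl chloride, O=C(Cl)C(=O)Cl
Why: Acid chloride formation through the Vilsmeier-type chloroiminium catalyst is routine for the related chromone-3-carboxylic acids, needs neither base nor heat, and touches none of the ethers.

Step 5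
Reactants: 9 5-(benzyloxy)-4-oxo-6-(3,4,5-trimethoxyphenyl)-4H-pyran-3-carbonyl chloride; 10 chromium hexacarbonyl, Cr(CO)6
Product: 13 pentacarbonyl{methoxy[5-(benzyloxy)-4-oxo-6-(3,4,5-trimethoxyphenyl)-4H-pyran-3-yl]methylidene}chromium, via disodium pentacarbonylchromate 11 (not isolated), via sodium acylchromate 12 (not isolated)
Conditions: 10, NaC10H8 (2.1 equiv), THF, −78 → 0 °C; 9, THF, −78 → 0 °C; evaporate; Me3OBF4 (1.1 equiv), CH2Cl2, 0 °C; argon throughout
Reagents that add atoms: trimethyloxonium tetrafluoroborate, C[O+](C)C.F[B-](F)(F)F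
Why: Semmelhack–Hegedus synthesis of Fischer carbenes: the strongly nucleophilic dianion 11 displaces chloride from 9 at low temperature and the anionic acyl oxygen of 12 outcompetes the neutral pyranone carbonyl for one equivalent of the Meerwein salt, a polarity that avoids a 3-metallated pyranone, which would be liable to ring-opening β-elimination and too weak a nucleophile for Cr(CO)6.

Step 6
Reactants: 14 chloroacetaldehyde dimethyl acetal (2-chloro-1,1-dimethoxyethane)
Product: 16 methoxyacetylene (methoxyethyne), via sodium methoxyacetylide 15 (not isolated)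
Conditions: NaNH2 (3 equiv), liq. NH3, −33 °C; evaporate NH3; cold sat. aq. NaCl, −20 °C; distil into cold THF
Reagents that add atoms: none
Why: Double base-induced β-elimination (methanol, then HCl) followed by deprotonation to the acetylide is the standard synthesis of alkoxyacetylenes from chloroacetaldehyde acetals, and the volatile product is freed by the aqueous quench and distilled straight into the solvent of the next step.

Step 7
Reactants: 13 pentacarbonyl{methoxy[5-(benzyloxy)-4-oxo-6-(3,4,5-trimethoxyphenyl)-4H-pyran-3-yl]methylidene}chromium; 16 methoxyacetylene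
Product: 18 3-(benzyloxy)-8-hydroxy-5,7-dimethoxy-2-(3,4,5-trimethoxyphenyl)-4H-chromen-4-one, via tricarbonylchromium arene complex 17 (not isolated)
Conditions: 16 (3 equiv, in portions), degassed THF (0.05 M), sealed tube, 45–50 °C, argon; then air, MeCN/CH2Cl2, rt
Reagents that add atoms: none
Why: Proposed new method: heating frees a coordination site on chromium (a cis carbonyl ligand leaves, and the neighbouring C4 carbonyl oxygen can hold the site as a hemilabile donor), methoxyacetylene binds and inserts into Cr=C to give a vinylcarbene, a carbonyl ligand migrates onto the new carbene carbon to give a chromium-bound dienylketene, and ring closure followed by a proton shift from C8a to oxygen gives the phenol as its Cr(CO)3 complex 17, which air strips to 18. The closest known reaction type is the Dötz benzannulation of alkenyl(methoxy)carbene complexes of zerovalent chromium with terminal alkynes, including 3-furyl complexes that close onto the carbon next to the ring oxygen; untested are an ynol ether as the alkyne and a 4-pyranone as the alkenyl part. Ring A, the only ring formed, closes by a six-electron electrocyclisation in which the ketene carbon (C8) bonds to the pyranone CH next to O1 (C8a), and the hydrogen on that carbon is what allows aromatisation. No stereocentre arises. The selectivity needed is the orientation of alkyne insertion, and it is secured twice: the unsubstituted alkyne carbon bonds to the carbene carbon for steric reasons, as with all terminal alkynes, and the same carbon is the nucleophilic end of the ynol ether and so matches the electrophilic carbene carbon, which puts H on C6 and OMe on C7 beside the CO-derived C8–OH. Phenol formation rather than five-ring closure is favoured by the alkenyl (not aryl) carbene, by THF and by an excess of alkyne, and the oxidative work-up is limited to air because stronger oxidants would take the para-methoxyphenol to the quinone.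

Step 8
Reactants: 18 3-(benzyloxy)-8-hydroxy-5,7-dimethoxy-2-(3,4,5-trimethoxyphenyl)-4H-chromen-4-one
Product: 19 3-(benzyloxy)-5,7,8-trimethoxy-2-(3,4,5-trimethoxyphenyl)-4H-chromen-4-one
Conditions: MeI (2 equiv), K2CO3 (2 equiv), acetone, reflux, argon
Reagents that add atoms: iodomethane, CI
Why: Williamson ether synthesis at the only acidic hydroxyl of 18, carried out promptly because the para-methoxyphenol is prone to oxidation, with no other nucleophilic site in the molecule.

Step 9
Reactants: 19 3-(benzyloxy)-5,7,8-trimethoxy-2-(3,4,5-trimethoxyphenyl)-4H-chromen-4-one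
Product: 21 3,5-dihydroxy-7,8-dimethoxy-2-(3,4,5-trimethoxyphenyl)-4H-chromen-4-one (3,5-dihydroxy-7,8,3',4',5'-pentamethoxyflavone), via bis(dichloroboryl) ether 20 (not isolated)
Conditions: BCl3 (3 equiv), C6HMe5 (3 equiv), CH2Cl2, −78 → 0 °C; then 1 M aq. HCl, rt
Reagents that add atoms: none
Why: Chelation-controlled Lewis acid ether cleavage: BCl3 bound to the C4 carbonyl reaches only the two flanking oxygens, so the 3-O-benzyl bond ionises at −78 °C (the benzyl cation is trapped by pentamethylbenzene before it can alkylate C6) and the peri 5-O-methyl group is lost on warming to 0 °C, while the unchelated methoxyls on C7, C8 and ring B stay intact as long as temperature and amount of BCl3 are limited.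

**Compound list**
1 | ethyl 4-(benzyloxy)-3-oxobutanoate | CCOC(=O)CC(=O)COCc1ccccc1 | starting material
2 | N,N-dimethylformamide dimethyl acetal | COC(OC)N(C)C | starting material
3 | ethyl 4-(benzyloxy)-2-[(dimethylamino)methylidene]-3-oxobutanoate | CCOC(=O)C(=CN(C)C)C(=O)COCc1ccccc1 | intermediate
4 | 3,4,5-trimethoxybenzoyl chloride | COc1cc(C(=O)Cl)cc(OC)c1OC | starting material
5 | ethyl 4-(benzyloxy)-2-[(dimethylamino)methylidene]-3,5-dioxo-5-(3,4,5-trimethoxyphenyl)pentanoate (C4 configurationally labile, enolised) | CCOC(=O)C(=CN(C)C)C(=O)C(OCc1ccccc1)C(=O)c1cc(OC)c(OC)c(OC)c1 | intermediate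
6 | ethyl 5-(benzyloxy)-4-oxo-6-(3,4,5-trimethoxyphenyl)-4H-pyran-3-carboxylate | CCOC(=O)c1coc(-c2cc(OC)c(OC)c(OC)c2)c(OCc2ccccc2)c1=O | intermediate
7 | trimethylstannyl 5-(benzyloxy)-4-oxo-6-(3,4,5-trimethoxyphenyl)-4H-pyran-3-carboxylate | C[Sn](C)(C)OC(=O)c1coc(-c2cc(OC)c(OC)c(OC)c2)c(OCc2ccccc2)c1=O | intermediate
8 | 5-(benzyloxy)-4-oxo-6-(3,4,5-trimethoxyphenyl)-4H-pyran-3-carboxylic acid | OC(=O)c1coc(-c2cc(OC)c(OC)c(OC)c2)c(OCc2ccccc2)c1=O | intermediate
9 | 5-(benzyloxy)-4-oxo-6-(3,4,5-trimethoxyphenyl)-4H-pyran-3-carbonyl chloride | ClC(=O)c1coc(-c2cc(OC)c(OC)c(OC)c2)c(OCc2ccccc2)c1=O | intermediate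
10 | chromium hexacarbonyl, Cr(CO)6 | O=C=[Cr](=C=O)(=C=O)(=C=O)(=C=O)=C=O | starting material
11 | disodium pentacarbonylchromate, Na2Cr(CO)5 | [Na+].[Na+].O=C=[Cr-2](=C=O)(=C=O)(=C=O)=C=O | intermediate
12 | sodium pentacarbonyl{[5-(benzyloxy)-4-oxo-6-(3,4,5-trimethoxyphenyl)-4H-pyran-3-yl]carbonyl}chromate | [Na+].[O-]C(c1coc(-c2cc(OC)c(OC)c(OC)c2)c(OCc2ccccc2)c1=O)=[Cr](=C=O)(=C=O)(=C=O)(=C=O)=C=O | intermediate
13 | pentacarbonyl{methoxy[5-(benzyloxy)-4-oxo-6-(3,4,5-trimethoxyphenyl)-4H-pyran-3-yl]methylidene}chromium | COC(c1coc(-c2cc(OC)c(OC)c(OC)c2)c(OCc2ccccc2)c1=O)=[Cr](=C=O)(=C=O)(=C=O)(=C=O)=C=O | intermediate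
14 | chloroacetaldehyde dimethyl acetal | COC(CCl)OC | starting material
15 | sodium methoxyacetylide | [Na+].[C-]#COC | intermediate
16 | methoxyacetylene | COC#C | intermediate
17 | tricarbonylchromium complex of 18, Cr(CO)3 bound η6 to ring A | O=c1c(OCc2ccccc2)c(-c2cc(OC)c(OC)c(OC)c2)oc2c(O)c(OC)cc(OC)c12.O=C=[Cr](=C=O)=C=O | intermediate
18 | 3-(benzyloxy)-8-hydroxy-5,7-dimethoxy-2-(3,4,5-trimethoxyphenyl)-4H-chromen-4-one | O=c1c(OCc2ccccc2)c(-c2cc(OC)c(OC)c(OC)c2)oc2c(O)c(OC)cc(OC)c12 | intermediate
19 | 3-(benzyloxy)-5,7,8-trimethoxy-2-(3,4,5-trimethoxyphenyl)-4H-chromen-4-one | O=c1c(OCc2ccccc2)c(-c2cc(OC)c(OC)c(OC)c2)oc2c(OC)c(OC)cc(OC)c12 | intermediate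
20 | 3,5-bis[(dichloroboranyl)oxy]-7,8-dimethoxy-2-(3,4,5-trimethoxyphenyl)-4H-chromen-4-one | COc1cc(-c2oc3c(OC)c(OC)cc(OB(Cl)Cl)c3c(=O)c2OB(Cl)Cl)cc(OC)c1OC | intermediate
21 | 3,5-dihydroxy-7,8-dimethoxy-2-(3,4,5-trimethoxyphenyl)-4H-chromen-4-one | COc1cc(-c2oc3c(OC)c(OC)cc(O)c3c(=O)c2O)cc(OC)c1OC | target

**Count and risks**
Total steps: 9. Longest linear sequence: 8 (steps 1, 2, 3, 4, 5, 7, 8, 9); step 6 is a one-step side branch.

Step 7 (the labelled step).
- Risk: the ynol ether may oligomerise on the unsaturated chromium centre. It may also attack the electrophilic CH next to the ring oxygen as a carbon nucleophile. The alkoxy-stabilised vinylcarbene formed after insertion may fail to take up CO and close to a five-membered ring.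
- Fallback (known chemistry; ring A is bought and ring C is closed last): it sets out from 4 and comes back at 21. Acid chloride 4 acylates commercial 1-(2-hydroxy-3,4,6-trimethoxyphenyl)ethan-1-one F1 (pyridine, rt) to 2-acetyl-3,5,6-trimethoxyphenyl 3,4,5-trimethoxybenzoate F2. Baker–Venkataraman rearrangement (KOH, pyridine, 50 °C) should give 1-(2-hydroxy-3,4,6-trimethoxyphenyl)-3-(3,4,5-trimethoxyphenyl)propane-1,3-dione F3. Cyclodehydration (H2SO4, AcOH) then gives 5,7,8-trimethoxy-2-(3,4,5-trimethoxyphenyl)-4H-chromen-4-one F4. C3-hydroxylation with dimethyldioxirane (acetone/CH2Cl2, 0 °C) gives 3-hydroxy-5,7,8-trimethoxy-2-(3,4,5-trimethoxyphenyl)-4H-chromen-4-one F5. BCl3 (CH2Cl2, −78 → 0 °C) removes only the chelated 5-methyl group and gives 21.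

Step 5.
- Risk: the strongly reducing dianion may transfer an electron to the electron-poor pyranone, or add to the CH next to the ring oxygen instead of substituting at the acyl chloride. The Meerwein salt may also methylate the pyranone carbonyl.
- Fallback (reversed polarity, classical Fischer route): it sets out from 8 and comes back at 13. Protodecarboxylation of 8 (Ag2CO3 cat., AcOH, DMSO, 120 °C) gives 3-(benzyloxy)-2-(3,4,5-trimethoxyphenyl)-4H-pyran-4-one F6. Carbonyl-directed zincation at C5 follows, with TMPZnCl·LiCl (TMP = 2,2,6,6-tetramethylpiperidin-1-yl) and MgCl2 in THF. This selectivity is known for C3 of chromones, and it bypasses electrophilic halogenation, in which ring B would compete. It gives the chlorozinc pyranone F7, and I2 converts this into 3-(benzyloxy)-5-iodo-2-(3,4,5-trimethoxyphenyl)-4H-pyran-4-one F8. Iodine–magnesium exchange (iPrMgCl·LiCl, THF, −40 °C, kept cold against ring opening) gives the pyranonylmagnesium chloride F9, which is added to 10. The resulting chloromagnesium acylchromate F10 is methylated with Me3OBF4 to 13.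

Step 3.
- Risk: the ethyl ester may hydrolyse slowly. Hydroxide transfer to the CH next to the ring oxygen may open the pyranone. The carboxylate may lose CO2 at 80 °C.
- Fallback (acidolysis in place of hydrolysis, through a change of ester): it sets out from 2 and 4 and comes back at 8. The starting ester is tert-butyl 4-(benzyloxy)-3-oxobutanoate F11, made from LiCH2CO2tBu and benzyloxyacetyl chloride (THF, −78 °C). It condenses with 2 to tert-butyl 4-(benzyloxy)-2-[(dimethylamino)methylidene]-3-oxobutanoate F12. LiN(SiMe3)2 and 4 (THF, −78 °C) give the acylated tert-butyl enaminone F13. On acidification this cyclises to tert-butyl 5-(benzyloxy)-4-oxo-6-(3,4,5-trimethoxyphenyl)-4H-pyran-3-carboxylate F14. Short exposure to CF3CO2H in CH2Cl2 (0 °C → rt) cleaves the tert-butyl ester to 8, conditions under which the acid-stable pyranone and the benzyl ether should persist.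

**Further compounds**
F1 | step 7 | 1-(2-hydroxy-3,4,6-trimethoxyphenyl)ethan-1-one | CC(=O)c1c(O)c(OC)c(OC)cc1OC
F2 | step 7 | 2-acetyl-3,5,6-trimethoxyphenyl 3,4,5-trimethoxybenzoate | CC(=O)c1c(OC(=O)c2cc(OC)c(OC)c(OC)c2)c(OC)c(OC)cc1OC
F3 | step 7 | 1-(2-hydroxy-3,4,6-trimethoxyphenyl)-3-(3,4,5-trimethoxyphenyl)propane-1,3-dione | COc1cc(C(=O)CC(=O)c2c(O)c(OC)c(OC)cc2OC)cc(OC)c1OC
F4 | step 7 | 5,7,8-trimethoxy-2-(3,4,5-trimethoxyphenyl)-4H-chromen-4-one | COc1cc(-c2cc(=O)c3c(OC)cc(OC)c(OC)c3o2)cc(OC)c1OC
F5 | step 7 | 3-hydroxy-5,7,8-trimethoxy-2-(3,4,5-trimethoxyphenyl)-4H-chromen-4-one | COc1cc(-c2oc3c(OC)c(OC)cc(OC)c3c(=O)c2O)cc(OC)c1OC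
F6 | step 5 | 3-(benzyloxy)-2-(3,4,5-trimethoxyphenyl)-4H-pyran-4-one | COc1cc(-c2occc(=O)c2OCc2ccccc2)cc(OC)c1OC
F7 | step 5 | chloro[5-(benzyloxy)-4-oxo-6-(3,4,5-trimethoxyphenyl)-4H-pyran-3-yl]zinc | COc1cc(-c2occ([Zn]Cl)c(=O)c2OCc2ccccc2)cc(OC)c1OC
F8 | step 5 | 3-(benzyloxy)-5-iodo-2-(3,4,5-trimethoxyphenyl)-4H-pyran-4-one | COc1cc(-c2occ(I)c(=O)c2OCc2ccccc2)cc(OC)c1OC
F9 | step 5 | chloro[5-(benzyloxy)-4-oxo-6-(3,4,5-trimethoxyphenyl)-4H-pyran-3-yl]magnesium | COc1cc(-c2occ([Mg]Cl)c(=O)c2OCc2ccccc2)cc(OC)c1OC
F10 | step 5 | chloromagnesium pentacarbonyl{[5-(benzyloxy)-4-oxo-6-(3,4,5-trimethoxyphenyl)-4H-pyran-3-yl]carbonyl}chromate | Cl[Mg+].[O-]C(c1coc(-c2cc(OC)c(OC)c(OC)c2)c(OCc2ccccc2)c1=O)=[Cr](=C=O)(=C=O)(=C=O)(=C=O)=C=O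
F11 | step 3 | tert-butyl 4-(benzyloxy)-3-oxobutanoate | CC(C)(C)OC(=O)CC(=O)COCc1ccccc1
F12 | step 3 | tert-butyl 4-(benzyloxy)-2-[(dimethylamino)methylidene]-3-oxobutanoate | CC(C)(C)OC(=O)C(=CN(C)C)C(=O)COCc1ccccc1
F13 | step 3 | tert-butyl 4-(benzyloxy)-2-[(dimethylamino)methylidene]-3,5-dioxo-5-(3,4,5-trimethoxyphenyl)pentanoate | CC(C)(C)OC(=O)C(=CN(C)C)C(=O)C(OCc1ccccc1)C(=O)c1cc(OC)c(OC)c(OC)c1
F14 | step 3 | tert-butyl 5-(benzyloxy)-4-oxo-6-(3,4,5-trimethoxyphenyl)-4H-pyran-3-carboxylate | CC(C)(C)OC(=O)c1coc(-c2cc(OC)c(OC)c(OC)c2)c(OCc2ccccc2)c1=O
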